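**Plan**
1. Atoms carry guaiane numbers: C1 (CH–O-acyl), C2–C3 (CH2CH2), C4=C5 (C15H2OH on C4), C6 (lactone CH–O), C7 (CH bearing C11(=C13)–C12), C8 (butenolide CH–O), C9=C10, C14 (butenolide carbonyl).
2. Retrosynthesis first removes the ester, the C9=C10 unsaturation and the C1 carbinol (C1 ketone 23). The array O=C1 / C5=C4 / C15–OH of the ten-membered ring is then re-closed across C1–C5 to a 5/7-fused 1-hydroxy-4,15-epoxy guaiane bis-lactone (22); forwards this is a Grob fragmentation.
3. 22 is cut at C11=C13 (Mannich methylenation), O6–C12 (lactonisation), C4–C15 (sulfur ylide), C1–C10 (samarium Reformatsky), C5–C6 (vinylcerium addition) and C7–C8 (aldol dimerisation of methyl 4-oxobutanoate).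
4. Forward order: C6–C14 chain, 8,14-lactone, cyclopentene joined at C6, seven-membered ring with the lactone as bridge, spiro-epoxide, 6,12-lactone and methylene, ten-membered ring by fragmentation, butenolide.
5. Stereochemistry: C7/C8 from D-proline catalysis, C6 by Felkin–Anh addition, C4=C5 geometry from the epoxide oxygen set cis to C6 plus antiperiplanar fragmentation, C1 by CBS reduction.

Key step: step 13

Assumption: C1, C5 and C10 of compounds 11–22 are written for the cis-fused hydroazulene series; all three are erased or re-set from step 13 onwards, so their sense does not affect the target.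

Step 1
Reactants: 1 methyl 4-oxobutanoate (two molecules)
Product: 2 dimethyl (3R,4R)-3-formyl-4-hydroxyheptanedioate
Conditions: D-proline (10 mol %), DMF, 4 °C
Reagents that add atoms: none
Why: Proline-catalysed enamine aldol reaction (aldehyde self-aldol): the D-proline enamine of one molecule of 1 adds to the formyl group of a second through the hydrogen-bonded chair transition state, which should give the anti aldol and set C7 and C8 (3R,4R) under catalyst control.

Step 2
Reactants: 2 dimethyl (3R,4R)-3-formyl-4-hydroxyheptanedioate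
Product: 3 methyl (3R)-4-oxo-3-[(2R)-5-oxooxolan-2-yl]butanoate
Conditions: PPTS (cat.), CH2Cl2, rt
Reagents that add atoms: none
Why: Acid-catalysed 5-exo-trig lactonisation of the C8 hydroxyl onto the C14 ester, preferred because closure onto the C12 ester would force the formyl group and the side chain cis on the new ring; no stereocentre is touched.

Step 3
Reactants: 3 methyl (3R)-4-oxo-3-[(2R)-5-oxooxolan-2-yl]butanoate; 4 6-bromo-1,4-dioxaspiro[4.4]non-6-ene
Product: 8 methyl (3R,4S)-4-[(tert-butyldimethylsilyl)oxy]-4-(1,4-dioxaspiro[4.4]non-6-en-6-yl)-3-[(2R)-5-oxooxolan-2-yl]butanoate, via vinyllithium 5 (not isolated), via vinylcerium reagent 6 (not isolated), via C6 cerium alkoxide 7 (not isolated)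
Conditions: 4, n-BuLi, THF, −78 °C; CeCl3, −78 °C; 3, −78 °C; then t-BuMe2SiOTf, 2,6-lutidine, −78 to 0 °C
Reagents that add atoms: tert-butyldimethylsilyl trifluoromethanesulfonate, CC(C)(C)[Si](C)(C)OS(=O)(=O)C(F)(F)F
Why: Bromine–lithium exchange and transmetallation give a weakly basic vinylcerium reagent whose 1,2-addition to the aldehyde should follow the Felkin–Anh model (attack anti to the C8 ring carbon, over the C7 hydrogen) and so set C6, and the alkoxide is silylated in the same flask before it can close onto the C12 ester.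

Step 4
Reactants: 8 silyl ether from step 3
Product: 10 methyl (3R,4S)-3-[(2R,4S)-4-bromo-5-oxooxolan-2-yl]-4-[(tert-butyldimethylsilyl)oxy]-4-(1,4-dioxaspiro[4.4]non-6-en-6-yl)butanoate, via ketene silyl acetal 9 (not isolated)
Conditions: LiN(SiMe3)2 (1.05 equiv), Me3SiCl, THF, −78 °C; then NBS, −78 °C
Reagents that add atoms: N-bromosuccinimide, O=C1CCC(=O)N1Br
Why: Lactone α-bromination through the ketene silyl acetal: the lactone α-CH2 (C10) is more acidic and less hindered than the α-CH2 of the acyclic ester (C11), so one equivalent of LiN(SiMe3)2 with Me3SiCl present should enolise only C10, and NBS then delivers bromine anti to the C8 substituent.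

Step 5
Reactants: 10 C10 bromo lactone
Product: 12 cyclopentanol (C5–H and C1–OH cis; C1–OH trans to the C6 chain), via C1 alkylborane 11 (not isolated)
Conditions: BH3·SMe2, THF, 0 °C; then H2O2, pH 7 phosphate buffer, 0 °C to rt
Reagents that add atoms: hydrogen peroxide, OO
Why: Hydroboration–oxidation: boron should add to C1, the less substituted olefinic carbon remote from the ketal oxygens, and hydrogen to C5 on the same face, which sets the C5 hydrogen and the C1 hydroxyl cis, both centres being of no lasting consequence.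

Step 6
Reactants: 12 cyclopentanol
Product: 13 cyclopentanone (C1 ketone; C4 ethylene ketal; C6 silyl ether; C10 bromo lactone)
Conditions: Dess–Martin periodinane, CH2Cl2, 0 °C to rt
Reagents that add atoms: none
Why: Dess–Martin oxidation converts the secondary C1 alcohol into the ketone under non-basic conditions that leave the α-bromo lactone, the ketal and the silyl ether untouched.

Step 7
Reactants: 13 bromo keto lactone
Product: 14 cis-fused hydroazulene (1α-OH, 5α-H, 10α-H) with 4,4-ethylenedioxy group, 6α-OSiMe2t-Bu, 7β-CH2CO2Me and the 14,8β-lactone bridge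
Conditions: SmI2 (2.2 equiv), THF, −78 °C
Reagents that add atoms: none
Why: Samarium diiodide-mediated intramolecular Reformatsky reaction: SmI2 reduces only the C10–Br bond and the samarium enolate adds to the C1 ketone through a chelated transition state, the new ring forcing C1 and C7 cis on the lactone (C10) and the tertiary carbinol being drawn as the cis-fused isomer.

Step 8
Reactants: 14 ketal
Product: 15 C4 ketone of 14 (all other groups unchanged)
Conditions: PPTS (cat.), acetone/H2O, 45 °C
Reagents that add atoms: water, O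
Why: Mild acid-catalysed hydrolysis of the dioxolane unmasks the C4 ketone while the secondary silyl ether, the ester and the lactone survive.

Step 9
Reactants: 15 C4 ketone
Product: 16 4β,15-spiro-epoxide (epoxide oxygen cis to C6; otherwise as 15)
Conditions: Me3S+ I−, KN(SiMe3)2, THF, −10 °C; then 15, −10 to 0 °C
Reagents that add atoms: trimethylsulfonium iodide, C[S+](C)C.[I-]
Why: Corey–Chaykovsky epoxidation: dimethylsulfonium methylide adds irreversibly to the C4 ketone from the face opposite the C5–C6 bond, which should place C15 trans and the epoxide oxygen cis to C6, and the ylide is too weak a base to deprotonate the tertiary alcohol.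

Step 10
Reactants: 16 epoxide
Product: 18 1α-hydroxy-4β,15-epoxy-13-norguaiane-12,6α:14,8β-diolide, via C6 hydroxy ester 17 (not isolated)
Conditions: Bu4NF, AcOH, THF, 0 °C to rt; then DBU (cat.), rt
Reagents that add atoms: none
Why: Fluoride-mediated desilylation frees the C6 hydroxyl, which closes onto the C12 methyl ester by base-catalysed 5-exo-trig lactonisation to give the trans-fused 6,12-lactone without touching the epoxide.

Step 11
Reactants: 18 bis-lactone
Product: 20 13-(dimethylamino)-1α-hydroxy-4β,15-epoxy-11βH-guaiane-12,6α:14,8β-diolide, via dilithium alkoxide-enolate 19 (not isolated)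
Conditions: LiN(iPr)2 (2.2 equiv), THF, −78 °C; then CH2=NMe2+ I−, −78 to −40 °C
Reagents that add atoms: N,N-dimethylmethyleneiminium iodide, C=[N+](C)C.[I-]
Why: Mannich reaction of the lactone enolate with Eschenmoser's salt: only C11 is enolised because C10 is a bridgehead of the bicyclo[4.2.1] lactone, the aldolate is stable at this temperature, and the iminium ion should enter anti to the C7 substituent.

Step 12
Reactants: 20 Mannich base
Product: 22 1α-hydroxy-4β,15-epoxy-5α,7α,10α-H-guai-11(13)-ene-12,6α:14,8β-diolide, via trimethylammonium iodide 21 (not isolated)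
Conditions: MeI, THF, rt; then aq. NaHCO3, CH2Cl2, rt
Reagents that add atoms: none
Why: Exhaustive N-methylation followed by base-induced β-elimination of trimethylamine (Hofmann-type E1cB) gives the α-methylene lactone under conditions that spare the epoxide.

Step 13
Reactants: 22 1-hydroxy-4,15-epoxy guaiane bis-lactone
Product: 23 (4E)-15-hydroxy-1-oxogermacra-4,11(13)-diene-12,6α:14,8β-diolide (10-H as in 22)
Conditions: Sc(OTf)3 (10 mol %), CH2Cl2, −40 to 0 °C
Reagents that add atoms: none
Why: Proposed new method: the Lewis acid binds the epoxide oxygen and, as the tertiary C4–O bond ionises, the antiperiplanar C1–C5 σ bond, pushed by the lone pair of the C1 hydroxyl, breaks in a concerted Grob fragmentation that gives the C1 ketone, the C4=C5 olefin and the C15 alkoxide. The closest known reaction type is the Lewis-acid-promoted fragmentation of bicyclic 3,4-epoxy alcohols and the Wharton–Grob fragmentation of 1,3-diol monosulfonates to cyclodecenones, whereas its use on a cis-hydroazulene lactone with a spiro 4,15-epoxide is untested. No ring-closing bond is formed: the ten-membered ring appears because the bond shared by the five- and seven-membered rings is cleaved. No stereocentre is created, and the olefin geometry follows from the antiperiplanar alignment, in which an epoxide oxygen cis to C6 on the cyclopentane places C3 cis to C6 in the product. The step needs fragmentation to outrun the 1,2-hydride shift to a C4 aldehyde and capture of C15 by the C1 hydroxyl, and the donor strength of the hydroxyl-bearing C1–C5 bond together with the envelope conformation that aligns it with C4–O should secure this.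

Step 14
Reactants: 23 keto alcohol
Product: 24 15-O-tert-butyldimethylsilyl ether of 23
Conditions: t-BuMe2SiCl, imidazole, DMF, 0 °C
Reagents that add atoms: tert-butyldimethylsilyl chloride, CC(C)(C)[Si](C)(C)Cl
Why: Imidazole-promoted silylation of the only free hydroxyl, the primary C15 alcohol, which also draws any transannular hemiketal back to the open hydroxy ketone.

Step 15
Reactants: 24 β-keto lactone
Product: 26 10-(phenylselanyl) derivative of 24 (selenium in place of the C10 hydrogen), via lithium enolate 25 (not isolated)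
Conditions: LiN(SiMe3)2 (1.05 equiv), THF, −78 °C; then PhSeBr, −78 °C
Reagents that add atoms: phenylselenenyl bromide, Br[Se]c1ccccc1
Why: Selenenylation of the lithium enolate of the β-keto lactone: C10 is the only doubly activated carbon, and selenium should take the place of the hydrogen because the lactone bridge keeps C1 and C7 cis.

Step 16
Reactants: 26 α-seleno ketone
Product: 27 (1S)-1-hydroxy derivative of 26
Conditions: (R)-2-methyl-CBS-oxazaborolidine (0.3 equiv), catecholborane, toluene, −78 °C
Reagents that add atoms: none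
Why: Corey–Bakshi–Shibata reduction: with the quaternary C10 as the large and the C2 methylene as the small substituent, the (R)-oxazaborolidine should deliver hydride to the face that gives the 1S alcohol, and catecholborane at low temperature spares the olefins and lactones.

Step 17
Reactants: 27 secondary alcohol
Product: 28 (1S)-1-isobutyryloxy derivative of 27
Conditions: (i-PrCO)2O, DMAP (cat.), pyridine, CH2Cl2, 0 °C to rt
Reagents that add atoms: isobutyric anhydride, CC(C)C(=O)OC(=O)C(C)C
Why: DMAP-catalysed acylation of the secondary C1 alcohol with isobutyric anhydride installs the ester with retention.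

Step 18
Reactants: 28 selenide ester
Product: 30 15-O-tert-butyldimethylsilyl ether of the target (C9=C10 butenolide), via selenoxide 29 (not isolated)
Conditions: NaIO4, NaHCO3, THF/H2O, 0 °C to rt
Reagents that add atoms: none
Why: Selenide oxidation and selenoxide syn-elimination: the selenoxide should eliminate towards C9 and away from the oxygen-bearing C1 to give the C9=C10 butenolide, and periodate is used so that the C4=C5 olefin is not epoxidised.

Step 19
Reactants: 30 silyl ether
Product: 31 target CNP0322767.4
Conditions: HF·pyridine, THF, 0 °C to rt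
Reagents that add atoms: none
Why: Fluoride-mediated cleavage of the primary silyl ether under mildly acidic conditions that the butenolide, the α-methylene lactone and the ester tolerate.

**Compound list**
1 | methyl 4-oxobutanoate | COC(=O)CCC=O | starting material
2 | dimethyl (3R,4R)-3-formyl-4-hydroxyheptanedioate | COC(=O)C[C@@H](C=O)[C@H](O)CCC(=O)OC | intermediate
3 | methyl (3R)-4-oxo-3-[(2R)-5-oxooxolan-2-yl]butanoate | COC(=O)C[C@@H](C=O)[C@H]1CCC(=O)O1 | intermediate
4 | 6-bromo-1,4-dioxaspiro[4.4]non-6-ene | BrC1=CCCC12OCCO2 | starting material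
5 | (1,4-dioxaspiro[4.4]non-6-en-6-yl)lithium (not isolated) | [Li]C1=CCCC12OCCO2 | intermediate
6 | dichloro(1,4-dioxaspiro[4.4]non-6-en-6-yl)cerium (not isolated) | Cl[Ce](Cl)C1=CCCC12OCCO2 | intermediate
7 | methyl (3S,4S)-4-(1,4-dioxaspiro[4.4]non-6-en-6-yl)-4-hydroxy-3-[(2R)-5-oxooxolan-2-yl]butanoate, present as its cerium alkoxide (not isolated) | COC(=O)C[C@H]([C@H]1CCC(=O)O1)[C@H](O)C2=CCCC23OCCO3 | intermediate
8 | methyl (3R,4S)-4-[(tert-butyldimethylsilyl)oxy]-4-(1,4-dioxaspiro[4.4]non-6-en-6-yl)-3-[(2R)-5-oxooxolan-2-yl]butanoate | COC(=O)C[C@H]([C@H]1CCC(=O)O1)[C@H](O[Si](C)(C)C(C)(C)C)C2=CCCC23OCCO3 | intermediate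
9 | C10=C14 ketene trimethylsilyl acetal of 8 (not isolated) | COC(=O)C[C@H]([C@H]1CC=C(O[Si](C)(C)C)O1)[C@H](O[Si](C)(C)C(C)(C)C)C2=CCCC23OCCO3 | intermediate
10 | methyl (3R,4S)-3-[(2R,4S)-4-bromo-5-oxooxolan-2-yl]-4-[(tert-butyldimethylsilyl)oxy]-4-(1,4-dioxaspiro[4.4]non-6-en-6-yl)butanoate | COC(=O)C[C@H]([C@H]1C[C@H](Br)C(=O)O1)[C@H](O[Si](C)(C)C(C)(C)C)C2=CCCC23OCCO3 | intermediate
11 | C1 alkylborane of 10, BH2 on C1 and H on C5 on the same face (not isolated) | COC(=O)C[C@H]([C@H]1C[C@H](Br)C(=O)O1)[C@H](O[Si](C)(C)C(C)(C)C)[C@@H]2[C@@H](B)CCC23OCCO3 | intermediate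
12 | cyclopentanol from 10: C5–H and C1–OH cis, C1–OH trans to the C6 chain, C4 ethylene ketal | COC(=O)C[C@H]([C@H]1C[C@H](Br)C(=O)O1)[C@H](O[Si](C)(C)C(C)(C)C)[C@@H]2[C@@H](O)CCC23OCCO3 | intermediate
13 | C1 ketone of 12 | COC(=O)C[C@H]([C@H]1C[C@H](Br)C(=O)O1)[C@H](O[Si](C)(C)C(C)(C)C)[C@@H]2C(=O)CCC23OCCO3 | intermediate
14 | cis-fused hydroazulene: 1α-OH, 5α-H, 10α-H, 4,4-ethylenedioxy, 6α-OSiMe2t-Bu, 7β-CH2CO2Me (7α-H), 14,8β-lactone bridge | COC(=O)C[C@H]1[C@H](O[Si](C)(C)C(C)(C)C)[C@H]2C3(OCCO3)CC[C@@]2(O)[C@@H]4C[C@H]1OC4=O | intermediate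
15 | C4 ketone of 14 | COC(=O)C[C@H]1[C@H](O[Si](C)(C)C(C)(C)C)[C@H]2C(=O)CC[C@@]2(O)[C@@H]3C[C@H]1OC3=O | intermediate
16 | 4β,15-epoxide from 15 (epoxide oxygen cis to C6, C15 trans to C6) | COC(=O)C[C@H]1[C@H](O[Si](C)(C)C(C)(C)C)[C@H]2[C@]4(CO4)CC[C@@]2(O)[C@@H]3C[C@H]1OC3=O | intermediate
17 | 6α-hydroxy methyl ester from 16 (not isolated) | COC(=O)C[C@H]1[C@H](O)[C@H]2[C@]4(CO4)CC[C@@]2(O)[C@@H]3C[C@H]1OC3=O | intermediate
18 | 1α-hydroxy-4β,15-epoxy-5α,7α,10α-H-13-norguaiane-12,6α:14,8β-diolide | C1C(=O)O[C@@H]2[C@H]3[C@]4(CO4)CC[C@@]3(O)[C@@H]5C[C@@H](OC5=O)[C@@H]12 | intermediate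
19 | dilithium C1 alkoxide / C11=C12 enolate of 18 (not isolated) | C1=C(O[Li])O[C@@H]2[C@H]3[C@]4(CO4)CC[C@@]3(O[Li])[C@@H]5C[C@@H](OC5=O)[C@@H]12 | intermediate
20 | 13-(dimethylamino)-1α-hydroxy-4β,15-epoxy-11βH-guaiane-12,6α:14,8β-diolide | CN(C)C[C@@H]1C(=O)O[C@@H]2[C@H]3[C@]4(CO4)CC[C@@]3(O)[C@@H]5C[C@@H](OC5=O)[C@@H]12 | intermediate
21 | 13-(trimethylammonio) iodide of 20 (not isolated) | C[N+](C)(C)C[C@@H]1C(=O)O[C@@H]2[C@H]3[C@]4(CO4)CC[C@@]3(O)[C@@H]5C[C@@H](OC5=O)[C@@H]12.[I-] | intermediate
22 | 1α-hydroxy-4β,15-epoxy-5α,7α,10α-H-guai-11(13)-ene-12,6α:14,8β-diolide | C=C1C(=O)O[C@@H]2[C@H]3[C@]4(CO4)CC[C@@]3(O)[C@@H]5C[C@@H](OC5=O)[C@@H]12 | intermediate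
23 | (4E)-15-hydroxy-1-oxogermacra-4,11(13)-diene-12,6α:14,8β-diolide (C3 cis to C6 on the olefin) | C=C1C(=O)O[C@@H]2/C=C(/CO)CCC(=O)[C@@H]3C[C@@H](OC3=O)[C@@H]12 | intermediate
24 | 15-O-tert-butyldimethylsilyl ether of 23 | C=C1C(=O)O[C@@H]2/C=C(/CO[Si](C)(C)C(C)(C)C)CCC(=O)[C@@H]3C[C@@H](OC3=O)[C@@H]12 | intermediate
25 | lithium C1=C10 enolate of 24 (not isolated) | C=C1C(=O)O[C@@H]2/C=C(/CO[Si](C)(C)C(C)(C)C)CCC(O[Li])=C3C[C@@H](OC3=O)[C@@H]12 | intermediate
26 | 10-(phenylselanyl) derivative of 24 (Se replaces 10-H) | C=C1C(=O)O[C@@H]2/C=C(/CO[Si](C)(C)C(C)(C)C)CCC(=O)[C@]3([Se]c4ccccc4)C[C@@H](OC3=O)[C@@H]12 | intermediate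
27 | (1S)-1-hydroxy derivative of 26 | C=C1C(=O)O[C@@H]2/C=C(/CO[Si](C)(C)C(C)(C)C)CC[C@H](O)[C@]3([Se]c4ccccc4)C[C@@H](OC3=O)[C@@H]12 | intermediate
28 | (1S)-1-(2-methylpropanoyloxy) derivative of 26 | C=C1C(=O)O[C@@H]2/C=C(/CO[Si](C)(C)C(C)(C)C)CC[C@H](OC(=O)C(C)C)[C@]3([Se]c4ccccc4)C[C@@H](OC3=O)[C@@H]12 | intermediate
29 | selenoxide of 28 (not isolated) | C=C1C(=O)O[C@@H]2/C=C(/CO[Si](C)(C)C(C)(C)C)CC[C@H](OC(=O)C(C)C)[C@]3([Se](=O)c4ccccc4)C[C@@H](OC3=O)[C@@H]12 | intermediate
30 | 15-O-tert-butyldimethylsilyl ether of the target | C=C1C(=O)O[C@@H]2/C=C(/CO[Si](C)(C)C(C)(C)C)CC[C@H](OC(=O)C(C)C)C3=C[C@@H](OC3=O)[C@@H]12 | intermediate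
31 | CNP0322767.4: (1S,4E)-15-hydroxy-1-(2-methylpropanoyloxy)germacra-4,9,11(13)-triene-12,6α:14,8β-diolide | C=C1C(=O)O[C@@H]2/C=C(/CO)CC[C@H](OC(=O)C(C)C)C3=C[C@@H](OC3=O)[C@@H]12 | target

**Totals**
Total step count: 19. Longest linear sequence: 19 steps (1 to 31; 4 is bought and enters in step 3).

**Steps most likely to fail**

Step 13 (labelled step). The ionised epoxide may undergo the 1,2-hydride shift to a C4 aldehyde, or be trapped at C15 by the C1 hydroxyl, before the C1–C5 bond breaks. The fallback cleaves the same bond homolytically by known reaction types. It sets out from 22 and generates the C1 alkoxy radical from the free alcohol (CeCl3 10 mol %, Bu4NCl, 400 nm light, MeCN, with 2,4,6-triisopropylbenzenethiol as hydrogen donor). β-Scission towards C5 gives the C1 ketone, the oxiranylcarbinyl radical opens to the C4=C5 olefin and a C15 alkoxy radical, and hydrogen-atom transfer from the thiol returns 23. The olefin geometry would then rest on the ring and not on the epoxide. No new compound is made (F0).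

Step 7. Proton transfer to the samarium enolate (simple debromination) or β-elimination at the ketone may outrun closure of the seven-membered ring. The fallback sets out from 13: triethylamine in CH2Cl2 eliminates HBr to the C9=C10 butenolide F1. Conjugate reduction of butenolide F1 with [(Ph3P)CuH]6 in toluene at −40 °C generates the C10 copper enolate regiospecifically, and its intramolecular aldol addition to the C1 ketone (copper-hydride reductive aldol cyclisation) comes back to the route at 14.

Step 3. The β-acyloxy aldehyde 3 may be enolised by the organometallic and lose the lactone carboxylate by β-elimination before addition occurs. The fallback sets out from 5 and 3: vinyllithium 5 is quenched with iodine to 6-iodo-1,4-dioxaspiro[4.4]non-6-ene F2. Vinyl iodide F2 is joined to 3 by a non-basic Nozaki–Hiyama–Kishi coupling (CrCl2, NiCl2 cat., DMF). Silylation of the resulting alcohol 7 (t-BuMe2SiOTf, 2,6-lutidine) comes back to the route at 8.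

Further compounds
F0 | step 13 | none | none
F1 | step 7 | C9=C10 butenolide analogue of 13 (13 minus HBr) | COC(=O)C[C@H]([C@H]1C=CC(=O)O1)[C@H](O[Si](C)(C)C(C)(C)C)[C@@H]2C(=O)CCC23OCCO3
F2 | step 3 | 6-iodo-1,4-dioxaspiro[4.4]non-6-ene | IC1=CCCC12OCCO2
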